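**Retrosynthetic overview**
1. Feature: in ring A (C3a–C4–C5–C6–C7–C7a) the furan oxygen O1 on C7a is para to the C5 methoxy group. Of the two carbons ortho to C7a, C7 holds the allyl group, so C3a is the only open site, and ring A is a masked 2-allyl-4-methoxyphenol.
2. Last disconnection: benzofuran ⇒ trans-2,3-dihydrobenzofuran. C6–OH is para to C3a, so freeing it from its pivalate opens a dehydrogenation through the p-quinone methide.
3. Key disconnection: C3–C3a and O1–C2 are cut together ⇒ pivalate-protected allyl methoxyphenol + (E)-isoelemicin, joined by an anodic [3+2] annulation.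
4. The phenol comes from isovanillin (O-allylation, Claisen shift to C2, pivalate, Baeyer–Villiger). The alkene comes from 3,4,5-trimethoxybenzaldehyde (Wittig, Z→E isomerisation).
5. Ring order: both benzene rings are bought. The O-heterocycle is the only ring made, first as a dihydrofuran (step 7), then aromatised (step 9).

Key step: step 7

Remark on the chemistry: the target has no stereocentre and no stereogenic double bond, so the achiral compound is the "single enantiomer". Compounds 14–16 are racemates drawn as one enantiomer.

**Step 1**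
Reactants: 1 isovanillin (3-hydroxy-4-methoxybenzaldehyde); 2 allyl bromide
Product: 3 3-(allyloxy)-4-methoxybenzaldehyde
Conditions: K2CO3, DMF, 50 °C
Reagents that add atoms: none
Why: Williamson ether synthesis; the phenoxide of 1 displaces bromide from the unhindered allylic halide (SN2) and the aldehyde is inert to carbonate.

**Step 2**
Reactants: 3 3-(allyloxy)-4-methoxybenzaldehyde
Product: 5 2-allyl-3-hydroxy-4-methoxybenzaldehyde, via ortho-dienone 4 (not isolated)
Conditions: N,N-diethylaniline, 190–200 °C, Ar
Reagents that add atoms: none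
Why: Aromatic Claisen rearrangement; of the two carbons ortho to the allyloxy group C4 carries OMe, so only the [3,3] shift to C2 gives a dienone (4) that can tautomerise back to a phenol.

**Step 3**
Reactants: 5 2-allyl-3-hydroxy-4-methoxybenzaldehyde
Product: 6 2-allyl-3-formyl-6-methoxyphenyl pivalate
Conditions: PivCl, Et3N, DMAP (cat.), CH2Cl2, 0 °C → rt
Reagents that add atoms: pivaloyl chloride, CC(C)(C)C(=O)Cl
Why: DMAP-catalysed O-acylation; the acylpyridinium ion reaches the flanked phenol, and the bulky ester silences this oxygen in the later oxidations and outlasts the formate cleavage of step 4.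

**Step 4**
Reactants: 6 2-allyl-3-formyl-6-methoxyphenyl pivalate
Product: 8 2-allyl-3-hydroxy-6-methoxyphenyl pivalate, via aryl formate 7 (not isolated)
Conditions: mCPBA (1.2 equiv), CH2Cl2, 0 °C → rt; aq. Na2S2O3/NaHCO3 wash; then MeOH, Et3N (cat.), rt
Reagents that add atoms: mCPBA, O=C(OO)c1cccc(Cl)c1
Why: Baeyer–Villiger oxidation; the aryl group para to OMe migrates in preference to hydrogen, the monosubstituted alkene is a slow partner for a near-stoichiometric peracid, and the formate 7 is methanolysed far faster than the hindered pivalate, which sits meta to the new OH and cannot migrate to it.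

**Step 5**
Reactants: 9 3,4,5-trimethoxybenzaldehyde
Product: 10 (E/Z)-1,2,3-trimethoxy-5-(prop-1-enyl)benzene (isoelemicin as a mixture of alkene isomers)
Conditions: EtPPh3Br, KOtBu, THF, 0 °C → rt
Reagents that add atoms: ethyltriphenylphosphonium bromide, CC[P+](c1ccccc1)(c1ccccc1)c1ccccc1.[Br-]
Why: Wittig olefination; the non-stabilised ethylidene ylide converts the non-enolisable aromatic aldehyde into the propenylarene, expected as an isomer mixture that step 6 corrects.

**Step 6**
Reactants: 10 (E/Z)-isoelemicin
Product: 11 (E)-isoelemicin, (E)-1,2,3-trimethoxy-5-(prop-1-enyl)benzene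
Conditions: PdCl2(MeCN)2 (5 mol %), CH2Cl2, rt
Reagents that add atoms: none
Why: Pd(II)-catalysed Z→E isomerisation of aryl alkenes; reversible addition/elimination at palladium funnels the mixture to the planar, conjugated and thermodynamically preferred E isomer.

**Step 7**
Reactants: 8 2-allyl-3-hydroxy-6-methoxyphenyl pivalate; 11 (E)-isoelemicin
Product: 14 rac-(2S,3S)-7-allyl-5-methoxy-3-methyl-2-(3,4,5-trimethoxyphenyl)-2,3-dihydrobenzofuran-6-yl pivalate (2,3-trans; one enantiomer drawn), via phenoxonium ion 12 (not isolated), via benzylic cation 13 (not isolated)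
Conditions: undivided cell, graphite anode, Pt cathode, nBu4NPF6 (0.1 M), HFIP (1,1,1,3,3,3-hexafluoropropan-2-ol)–CH2Cl2, constant current at low current density with the anode held on the phenol wave located by CV, ca. 2.2 F mol−1, rt; 11 (2 equiv)
Reagents that add atoms: none
Why: Loss of two electrons and one proton from the p-methoxyphenol 8 at the anode (H2 at the cathode) gives the methoxy-stabilised phenoxonium ion 12, the methyl-bearing alkene carbon of 11 adds to its unsubstituted ortho carbon to form C3–C3a, the trimethoxybenzyl cation 13 is caught by the dienone oxygen to form O1–C2, and loss of the C3a proton restores the arene. The closest known reaction is the anodic (or hypervalent-iodine) oxidative [3+2] cycloaddition of p-methoxyphenols with electron-rich (E)-propenylarenes to trans-2-aryl-3-methyl-2,3-dihydrobenzofurans, here applied to a new pair of partners. The one new ring, the dihydrofuran, closes stepwise and polar, and its last event is a 5-exo-trig capture of the cation (counted on its quinoid form) by oxygen. C2 and C3 are fixed relative to each other in that closure, because the freely rotating cation 13 should close through the envelope that puts aryl and methyl on opposite faces, so the trans racemate is expected whatever the alkene geometry and no absolute control is needed since step 9 erases both centres. Site selectivity for C3a over C7 and the ipso carbon C5 rests on the substrate, because the C7 allyl group and the C6 acyloxy group crowd C7, an adduct at C7 or C5 cannot rearomatise, and HFIP is too poor a nucleophile to intercept 12 at C5. Chemoselectivity rests on the phenol being the most easily oxidised component, since the 4-OMe of 11 is twisted out of conjugation by its neighbours, the acyloxy-bearing product should oxidise later, and the terminal alkene and the ester are inert at this potential.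

**Step 8**
Reactants: 14 rac-trans-dihydrobenzofuranyl pivalate
Product: 15 rac-(2S,3S)-7-allyl-5-methoxy-3-methyl-2-(3,4,5-trimethoxyphenyl)-2,3-dihydrobenzofuran-6-ol (2,3-trans; one enantiomer drawn)
Conditions: NaOMe (1.5 equiv), MeOH–THF, 0 °C → rt, Ar; AcOH quench
Reagents that add atoms: none
Why: Base-mediated transesterification (methanolysis) of an aryl ester; the phenoxide is a good leaving group even from a pivalate, methoxide at room temperature does not move the allyl double bond, and C2–H and C3–H are not acidic, so the trans relationship is kept.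

**Step 9**
Reactants: 15 rac-trans-7-allyl-6-hydroxy-dihydrobenzofuran
Product: 17 7-allyl-5-methoxy-3-methyl-2-(3,4,5-trimethoxyphenyl)benzofuran-6-ol (target), via p-quinone methide 16 (not isolated)
Conditions: DDQ (1.0 equiv, slow addition), CH2Cl2, 0 °C → rt
Reagents that add atoms: none
Why: DDQ dehydrogenation of a 2-aryl-2,3-dihydrobenzofuran; with C6–OH para to C3a, hydride loss from the tertiary benzylic C3–H gives the p-quinone methide 16 (stabilised by O1 as a vinylogous ester), whose C2–H, benzylic and α to oxygen, is lost in a prototropic shift that restores ring A and creates C2=C3, while one equivalent of oxidant at low temperature is meant to spare the C7 allyl CH2.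

**Compound list**
1 | isovanillin (3-hydroxy-4-methoxybenzaldehyde) | O=Cc1ccc(OC)c(O)c1 | starting material
2 | allyl bromide | C=CCBr | starting material
3 | 3-(allyloxy)-4-methoxybenzaldehyde | C=CCOc1cc(C=O)ccc1OC | intermediate
4 | 6-allyl-5-formyl-2-methoxycyclohexa-2,4-dien-1-one (ortho-dienone, racemic, not isolated) | C=CCC1C(=O)C(OC)=CC=C1C=O | intermediate
5 | 2-allyl-3-hydroxy-4-methoxybenzaldehyde | C=CCc1c(C=O)ccc(OC)c1O | intermediate
6 | 2-allyl-3-formyl-6-methoxyphenyl pivalate | C=CCc1c(C=O)ccc(OC)c1OC(=O)C(C)(C)C | intermediate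
7 | 2-allyl-3-(formyloxy)-6-methoxyphenyl pivalate (aryl formate, not isolated) | C=CCc1c(OC=O)ccc(OC)c1OC(=O)C(C)(C)C | intermediate
8 | 2-allyl-3-hydroxy-6-methoxyphenyl pivalate | C=CCc1c(O)ccc(OC)c1OC(=O)C(C)(C)C | intermediate
9 | 3,4,5-trimethoxybenzaldehyde | COc1cc(C=O)cc(OC)c1OC | starting material
10 | (E/Z)-1,2,3-trimethoxy-5-(prop-1-enyl)benzene (isomer mixture) | CC=Cc1cc(OC)c(OC)c(OC)c1 | intermediate
11 | (E)-isoelemicin | C/C=C/c1cc(OC)c(OC)c(OC)c1 | intermediate
12 | phenoxonium ion of 8, drawn as the O-methyl oxocarbenium form of the cyclohexadienone (not isolated) | C=CCC1=C(OC(=O)C(C)(C)C)C(=[O+]C)C=CC1=O | intermediate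
13 | 3,4,5-trimethoxybenzyl cation with the C3–C3a bond formed, ring A as 2,4-cyclohexadienone (not isolated) | C=CCC1=C(OC(=O)C(C)(C)C)C(OC)=CC(C(C)[CH+]c2cc(OC)c(OC)c(OC)c2)C1=O | intermediate
14 | rac-(2S,3S)-7-allyl-5-methoxy-3-methyl-2-(3,4,5-trimethoxyphenyl)-2,3-dihydrobenzofuran-6-yl pivalate (trans) | C=CCc1c(OC(=O)C(C)(C)C)c(OC)cc2c1O[C@H](c1cc(OC)c(OC)c(OC)c1)[C@H]2C | intermediate
15 | rac-(2S,3S)-7-allyl-5-methoxy-3-methyl-2-(3,4,5-trimethoxyphenyl)-2,3-dihydrobenzofuran-6-ol (trans) | C=CCc1c(O)c(OC)cc2c1O[C@H](c1cc(OC)c(OC)c(OC)c1)[C@H]2C | intermediate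
16 | 7-allyl-5-methoxy-3-methyl-2-(3,4,5-trimethoxyphenyl)benzofuran-6(2H)-one (p-quinone methide, racemic at C2, not isolated) | C=CCC1=C2O[C@H](c3cc(OC)c(OC)c(OC)c3)C(C)=C2C=C(OC)C1=O | intermediate
17 | 7-allyl-5-methoxy-3-methyl-2-(3,4,5-trimethoxyphenyl)benzofuran-6-ol | C=CCc1c(O)c(OC)cc2c(C)c(-c3cc(OC)c(OC)c(OC)c3)oc12 | target

**Totals**
Total step count: 9. Longest linear sequence: 7 (steps 1, 2, 3, 4, 7, 8, 9).

**Steps most likely to fail**

Step 7.
- What may go wrong: the alkene partner may be oxidised alongside the phenol and its radical cation may self-couple. The benzylic cation may collapse onto carbon C7 instead of oxygen ([5+2] mode). The product may be oxidised further at the electrode, and phenol-derived films may foul the anode.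
- Fallback, from 8 and back at 14: oxidation and bond formation are separated.
- 8 is oxidised with PhI(OAc)2 in methanol to the isolable quinone monoketal 2-allyl-4,4-dimethoxy-3-(pivaloyloxy)cyclohexa-2,5-dien-1-one F1.
- F1 is then ionised with TMSOTf (or SnCl4) in MeCN–CH2Cl2 at −40 °C in the presence of 11.
- The same cation 12 arises by loss of methanol, with no oxidant or electrode in contact with the alkene.
- The acid-promoted cycloaddition of quinone monoketals with propenylarenes is established chemistry and should lead to 14.

Step 9.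
- What may go wrong: hydride may be abstracted from the doubly activated (allylic and benzylic) CH2 on C7 in competition with C3–H, followed by electrocyclisation onto the C6 oxygen. The electron-rich phenolic product may also be oxidised further.
- Fallback, from 1 (using 2 and 11) and back at 17: the allyl group is introduced only after the furan is aromatic.
- 1 is pivaloylated to 5-formyl-2-methoxyphenyl pivalate F2.
- Baeyer–Villiger oxidation gives 5-(formyloxy)-2-methoxyphenyl pivalate F3, and methanolysis gives 5-hydroxy-2-methoxyphenyl pivalate F4.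
- The anodic annulation with 11 under the conditions of step 7 should engage the ortho carbon para to the acyloxy group, because the other ortho carbon lies between two oxygen substituents. It should give rac-(2S,3S)-5-methoxy-3-methyl-2-(3,4,5-trimethoxyphenyl)-2,3-dihydrobenzofuran-6-yl pivalate F5.
- DDQ in refluxing dioxane, now with no allyl group present, should give 5-methoxy-3-methyl-2-(3,4,5-trimethoxyphenyl)benzofuran-6-yl pivalate F6.
- NaOMe/MeOH frees 5-methoxy-3-methyl-2-(3,4,5-trimethoxyphenyl)benzofuran-6-ol F7.
- Allyl bromide 2 and K2CO3 give 6-(allyloxy)-5-methoxy-3-methyl-2-(3,4,5-trimethoxyphenyl)benzofuran F8.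
- An aromatic Claisen rearrangement (N,N-diethylaniline, 200 °C) can end only at C7, since C5 carries OMe, and delivers 17.

Step 4.
- What may go wrong: the peracid may epoxidise the terminal alkene while the flanked aldehyde reacts slowly. Hydrogen may migrate instead of aryl, giving the acid oxidation level.
- Fallback, from 1 and back at 8: the alkene enters after the peracid step, and bromine holds its place.
- 1 is brominated (Br2, NaOAc, Fe cat., AcOH) between CHO and OH to 2-bromo-3-hydroxy-4-methoxybenzaldehyde F9.
- PivCl/Et3N gives 2-bromo-3-formyl-6-methoxyphenyl pivalate F10.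
- mCPBA gives 2-bromo-3-(formyloxy)-6-methoxyphenyl pivalate F11, and methanolysis gives 2-bromo-3-hydroxy-6-methoxyphenyl pivalate F12.
- Stille coupling of F12 with allyltributylstannane (Pd(PPh3)4, DMF, 90 °C) installs the allyl group and gives 8.

**Further compounds**
F1 | step 7 | 2-allyl-4,4-dimethoxy-3-(pivaloyloxy)cyclohexa-2,5-dien-1-one | C=CCC1=C(OC(=O)C(C)(C)C)C(OC)(OC)C=CC1=O
F2 | step 9 | 5-formyl-2-methoxyphenyl pivalate | O=Cc1ccc(OC)c(OC(=O)C(C)(C)C)c1
F3 | step 9 | 5-(formyloxy)-2-methoxyphenyl pivalate | O=COc1ccc(OC)c(OC(=O)C(C)(C)C)c1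
F4 | step 9 | 5-hydroxy-2-methoxyphenyl pivalate | Oc1ccc(OC)c(OC(=O)C(C)(C)C)c1
F5 | step 9 | rac-(2S,3S)-5-methoxy-3-methyl-2-(3,4,5-trimethoxyphenyl)-2,3-dihydrobenzofuran-6-yl pivalate (trans) | c1c(OC(=O)C(C)(C)C)c(OC)cc2c1O[C@H](c1cc(OC)c(OC)c(OC)c1)[C@H]2C
F6 | step 9 | 5-methoxy-3-methyl-2-(3,4,5-trimethoxyphenyl)benzofuran-6-yl pivalate | c1c(OC(=O)C(C)(C)C)c(OC)cc2c(C)c(-c3cc(OC)c(OC)c(OC)c3)oc12
F7 | step 9 | 5-methoxy-3-methyl-2-(3,4,5-trimethoxyphenyl)benzofuran-6-ol | Oc1cc2oc(-c3cc(OC)c(OC)c(OC)c3)c(C)c2cc1OC
F8 | step 9 | 6-(allyloxy)-5-methoxy-3-methyl-2-(3,4,5-trimethoxyphenyl)benzofuran | C=CCOc1cc2oc(-c3cc(OC)c(OC)c(OC)c3)c(C)c2cc1OC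
F9 | step 4 | 2-bromo-3-hydroxy-4-methoxybenzaldehyde | O=Cc1ccc(OC)c(O)c1Br
F10 | step 4 | 2-bromo-3-formyl-6-methoxyphenyl pivalate | O=Cc1ccc(OC)c(OC(=O)C(C)(C)C)c1Br
F11 | step 4 | 2-bromo-3-(formyloxy)-6-methoxyphenyl pivalate | O=COc1ccc(OC)c(OC(=O)C(C)(C)C)c1Br
F12 | step 4 | 2-bromo-3-hydroxy-6-methoxyphenyl pivalate | Oc1ccc(OC)c(OC(=O)C(C)(C)C)c1Br
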